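The runs are simulated for substances that don't exist; noise was put on by code.

The elm run charges Z at 46.7% of its G, and its readings of E and L together lie between 45.8% and 47.5% of the G charged from the first reading on. Each E and each L costs one Z, so at the bench I compare two charges. For the flask asked about that is 70.0%, and I call it the cover, the Z charged as a fraction of the G charged. With a cover below one and these steps, Z is the limiting reagent: once it is used up, E and L together stand at the cover, and the rest of the G charged stays as G and D.

The border is a cover of one. The maple run has 104%, and at its last reading G reads 0% while E and L together read 99.9%, so there the sum stops at the G charged. The flask lies below that border. The elm readings were already flat at 10.0 min and the flask gets the longer time of 2.5 h, so I expect E and L in the flask to sum to 70.0%, with 30.0% left as G and D. The cover gives no split between E and L.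

| flask | G | Z | remark | time |
|---|---|---|---|---|
| maple | 0.54 M | 0.56 M | run made earlier |  |
| elm | 1.2 M | 0.56 M | run made earlier |  |
| cedar | 0.80 M | 0.84 M | run made earlier |  |
| flask | 0.80 M | 0.560 M |  | 2.5 h |

| run | time / min | E / % | L / % | G / % |
|---|---|---|---|---|
| maple | 10.0 | 58.1 | 29.8 | 9.7 |
| maple | 30.0 | 62.8 | 33.3 | 3.0 |
| maple | 60.0 | 64.8 | 34.8 | 1.6 |
| maple | 80.0 | 64.0 | 35.0 | 0 |
| maple | 120 | 65.6 | 34.3 | 0 |
| elm | 10.0 | 32.5 | 13.3 | 39.3 |
| elm | 20.0 | 33.4 | 13.8 | 39.8 |
| elm | 30.0 | 33.3 | 13.6 | 39.1 |
| elm | 60.0 | 33.6 | 13.9 | 39.5 |
| elm | 120 | 32.1 | 13.8 | 39.7 |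
| cedar | 25.0 | 68.0 | 30.7 | 2.0 |
| cedar | 50.0 | 68.6 | 30.9 | 1.9 |
| cedar | 80.0 | 68.7 | 30.9 | 0 |
| cedar | 90.0 | 68.7 | 31.3 | 0.1 |
| cedar | 120 | 69.6 | 30.6 | 0 |

(readings scatter by 0.5 percentage points)

- amounts and yields of E count J too
- given per volume of solution although it is solid: J
- candidate steps: J <-> E; G + Z -> E; Z + D -> L; G <-> D
- in a conversion D counts as not yet reacted
- the reaction counts as stopped when no species that holds the G changes by six tenths of a point or more over the second half of the time

1. which holds at 2.5 h: what has brought the reaction to rest, or that it has not come to rest (D counts as not reacted) (all of G has reacted / Z has run out first / forward and back rates have come level / it is still moving)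
2. amount of E at 2.5 h, in percent of the G charged
3. amount of L at 2.5 h, in percent of the G charged

The forecast says Z has run out first, with E 48% and L 22%, on the ground that “Z is limiting”. Its sum is 70.0%, and it interpolates the split between elm and maple.

The flask gives the answer "Z has run out first", with Z at 0% of its charge, E 47.2% and L 22.8% at 2.50 h, by these steps:

    J ⇌ E, rate k1*(cs1 - [E]) while solid is left; crystals form when [E] > cs1 (solubility = 19.0 mM, k = 0.0434 /s)
    G + Z → E (k = 0.0137 /M/s)
    Z + D → L (k = 0.0376 /M/s)
    G ⇌ D (K = 0.347, k = 0.00579 /s)

G + Z to E and Z + D to L run while Z is there: at 0.250 h Z is down to 0.470% of its own charge, and E and L stand at 47.1% and 22.6%. At 2.50 h, with Z at 0%, E and L sum to 70.0% against the cover of 70.0%, and G and D hold 30.0%. A neighbour with a cover of 27.5% ends with E and L summing to 27.5%.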